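**Retrosynthetic overview** (chromane numbering: O1, C2, C3, C4, C4a, C5, C6, C7, C8, C8a; ring A = carbocycle C4a–C8a, ring B = pyranone)
1. Target ⇒ methyl ester ⇒ chromanone-fused acylphloroglucinol: the quaternary C6 is set last by a catalyst-controlled dearomative Tsuji–Trost prenylation.
2. Ring B ⇒ o-tigloylphenol by quinine-catalysed oxa-Michael closure (C2, C3); the tigloyl group comes from a salicylaldehyde and 2-butyne by hydroacylation.
3. Ring A ⇒ 3-siloxycyclobutenone + siloxyalkyne: thermal four-to-six ring expansion (4π opening, ketene–alkyne [2+2], 4π opening, 6π closure).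
4. Cyclobutenone ⇒ aldoketene from desymmetrised 3-phenylglutaric anhydride (benzylic centre) + siloxyalkyne from (−)-α-pinene (both cyclobutane centres) by Kowalski homologation.
5. Enabling feature: ring A carries oxygen on C5, C7 and C8a alternating with carbon on C4a, C6 and C8, which maps onto ketene C=O (→C8a), the siloxyalkyne (→C4a, C5) and the cyclobutenone (→C6, C7, C8). Ring order: cyclobutane (chiral pool) → cyclobutenone → ring A → ring B.

Key step: step 9

Remark on the chemistry: the target is treated as the C7-keto/C5-enol tautomer drawn in its SMILES (one form of an equilibrating β-triketone); 3,3-diethoxyprop-1-yne and tert-butyl (2-methylbut-3-en-2-yl) carbonate are taken as catalogue compounds.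

**Step 1**
Reactants: 1 (−)-α-pinene
Product: 2 (1R,3R)-cis-pinonic acid
Conditions: RuCl3·xH2O (2 mol %), NaIO4 (4 equiv), MeCN/EtOAc/H2O, 0 °C → rt
Reagents that add atoms: sodium periodate, [Na+].[O-]I(=O)(=O)=O; water, O
Why: RuO4-type oxidative cleavage of the trisubstituted ring alkene should give the keto acid without touching the two cyclobutane stereocentres, which come from the chiral pool with their cis relationship fixed by the former bicycle.

**Step 2**
Reactants: 2 (1R,3R)-cis-pinonic acid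
Product: 3 methyl (1R,3R)-cis-pinonate
Conditions: MeI (1.5 equiv), KHCO3 (2 equiv), DMF, rt
Reagents that add atoms: iodomethane, CI
Why: SN2 O-methylation of the carboxylate under hydrogencarbonate, a base too weak to enolise the methyl ketone, should leave the epimerisable C3 centre intact.

**Step 3**
Reactants: 3 methyl (1R,3R)-cis-pinonate
Product: 4 methyl 2-[(1R,3S)-2,2-dimethyl-3-(prop-1-en-2-yl)cyclobutyl]acetate
Conditions: Ph3PCH3Br (1.3 equiv), NaN(SiMe3)2 (1.25 equiv), THF, 0 °C; then 3, −78 → 0 °C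
Reagents that add atoms: methyltriphenylphosphonium bromide, C[P+](c1ccccc1)(c1ccccc1)c1ccccc1.[Br-]
Why: Wittig methylenation of the methyl ketone with the pre-formed ylide (no excess base) at low temperature should outrun α-epimerisation and does not touch the ester.

**Step 4**
Reactants: 4 methyl 2-[(1R,3S)-2,2-dimethyl-3-(prop-1-en-2-yl)cyclobutyl]acetate
Product: 7 pinene-derived siloxyalkyne (triisopropylsilyl ynol ether), via lithium dibromoenolate 5 (not isolated), via lithium ynolate 6 (not isolated)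
Conditions: CH2Br2 (2.2 equiv), lithium 2,2,6,6-tetramethylpiperidide (2.1 equiv), THF, −78 °C; then n-BuLi (3 equiv), −78 °C → rt; then i-Pr3SiCl (1.5 equiv), −78 → 0 °C
Reagents that add atoms: dibromomethane, BrCBr; triisopropylsilyl chloride, CC(C)[Si](Cl)(C(C)C)C(C)C
Why: Kowalski ester homologation: LiCHBr2 adds to the ester, the dibromoketone enolate 5 undergoes bromine–lithium exchange and 1,2-shift to ynolate 6, and the bulky silyl chloride traps it on oxygen as the isolable siloxyalkyne, the remote stereocentres being untouched.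

**Step 5**
Reactants: 8 3-phenylglutaric anhydride
Product: 9 (3S)-5-methoxy-5-oxo-3-phenylpentanoic acid
Conditions: MeOH (10 equiv), (DHQD)2AQN (10 mol %; or its pseudo-enantiomer (DHQ)2AQN), Et2O, −40 °C
Reagents that add atoms: methanol, CO
Why: Cinchona-alkaloid-catalysed enantioselective desymmetrising methanolysis of the prochiral anhydride should set the benzylic stereocentre; the half-ester is a known compound, so the catalyst pseudo-enantiomer that gives the (S)-acid is identified by optical rotation.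

**Step 6**
Reactants: 9 (3S)-5-methoxy-5-oxo-3-phenylpentanoic acid
Product: 10 methyl (3R)-5-chloro-5-oxo-3-phenylpentanoate
Conditions: (COCl)2 (1.2 equiv), DMF (cat.), CH2Cl2, 0 °C → rt
Reagents that add atoms: oxalyl chloride, O=C(Cl)C(=O)Cl
Why: Standard acid chloride formation through the chloroiminium species; the stereocentre is β to the acyl group and cannot epimerise (the descriptor changes only by priority).

**Step 7**
Reactants: 10 methyl (3R)-5-chloro-5-oxo-3-phenylpentanoate; 7 pinene-derived siloxyalkyne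
Product: 12 3-siloxycyclobutenone carrying both side chains (epimer mixture at the ring CH), via aldoketene 11 (not isolated)
Conditions: Et3N (1.5 equiv), CH2Cl2, 25 °C, 10 (1.3 equiv) added over 4 h to 7 and Et3N; rapid filtration through Et3N-deactivated silica
Reagents that add atoms: none
Why: Dehydrochlorination gives aldoketene 11, which should undergo the known regioselective [2+2] cycloaddition of ketenes with siloxyalkynes (ketene carbonyl carbon to the alkyne carbon β to oxygen); the new ring CH forms as an epimer mixture that is erased in step 9.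

**Step 8**
Reactants: 13 3,3-diethoxyprop-1-yne
Product: 16 (3,3-diethoxyprop-1-yn-1-yl)oxy(triisopropyl)silane, via lithium acetylide 14 (not isolated), via lithium ynolate 15 (not isolated)
Conditions: LiN(SiMe3)2 (1.05 equiv), THF, −78 °C; t-BuOOLi [from t-BuOOH (1.1 equiv) + LiN(SiMe3)2], −78 → 0 °C; i-Pr3SiOTf (1.2 equiv), −78 → 0 °C
Reagents that add atoms: tert-butyl hydroperoxide, CC(C)(C)OO; triisopropylsilyl trifluoromethanesulfonate, CC(C)[Si](OS(=O)(=O)C(F)(F)F)(C(C)C)C(C)C
Why: Electrophilic oxygen transfer from lithium tert-butyl peroxide to the lithium acetylide gives the ynolate, which is silylated on oxygen; this is the established conversion of terminal alkynes into siloxyalkynes and the acetal is inert to it.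

**Step 9**
Reactants: 12 3-siloxycyclobutenone; 16 (3,3-diethoxyprop-1-yn-1-yl)oxy(triisopropyl)silane
Product: 22 hexasubstituted salicylaldehyde (free OH at C8a; CHO at C4a; silyl ethers at C5 and C7), via vinylketene 17 (not isolated), via vinylcyclobutenone 18 (not isolated), via dienylketene 19 (not isolated), via cyclohexadienone 20 (not isolated), via phenol acetal 21 (not isolated)
Conditions: 12 (1.0 equiv), 16 (1.5 equiv), toluene, 90 °C, sealed tube, argon; then PPTS (0.2 equiv), acetone/H2O 10:1, rt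
Reagents that add atoms: water, O
Why: Heating opens cyclobutenone 12 by conrotatory 4π cleavage of its C(=O)–CH bond to vinylketene 17, whose ketene carbon adds to the carbon β to oxygen of siloxyalkyne 16 in a [2+2] cycloaddition to give vinylcyclobutenone 18; this reopens (4π) to dienylketene 19, closes by disrotatory 6π-electrocyclisation to dienone 20 and tautomerises to phenol 21, after which mild acid unmasks the aldehyde. The closest known reaction type is the Danheiser benzannulation of cyclobutenones with siloxyalkynes, run here with a 3-siloxycyclobutenone so that the 1,3,5-trioxygenated pattern results. Ring closures: the transient four-membered ring of 18 by ketene–alkyne [2+2], and ring A by thermal 6π-electrocyclisation, a net two-carbon expansion of the cyclobutenone to the six-carbon ring. No permanent stereocentre is created: the ring CH of 12 and the quaternary carbon of 18 become sp2, while the benzylic and cyclobutane centres never sit next to a carbonyl or cationic site and are carried through unchanged. The selectivity needed is the regiochemistry of the [2+2], which places the free OH at C8a (between C4a and C8) and the two silyl ethers at C5 and C7; it is secured by the polarisation of the ketene (electrophilic at the carbonyl carbon) and of the siloxyalkyne (nucleophilic at the carbon β to oxygen).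

**Step 10**
Reactants: 22 hexasubstituted salicylaldehyde; 23 but-2-yne
Product: 24 o-tigloylphenol [(2E)-2-methylbut-2-enoyl ketone at C4a]
Conditions: [RhCl(cod)]2 (2.5 mol %), dppf (5 mol %), Na2CO3 (5 mol %), but-2-yne (5 equiv), toluene, 80 °C, sealed tube
Reagents that add atoms: none
Why: Phenoxide-directed aldehyde C–H activation at monovalent rhodium and syn hydroacylation of the symmetrical alkyne (intermolecular alkyne hydroacylation of salicylaldehydes) should give the E-enone, i.e. the tigloyl ketone, with no regiochemical issue and without touching the hindered 1,1-disubstituted alkene.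

**Step 11**
Reactants: 24 o-tigloylphenol
Product: 26 (2R,3R)-trans-2,3-dimethylchromanone bis(silyl ether), via cis-chromanone 25 (not isolated)
Conditions: (−)-quinine (20 mol %), chlorobenzene, 10 °C; then Et3N (1 equiv), CH2Cl2, rt
Reagents that add atoms: none
Why: Cinchona-alkaloid-catalysed asymmetric intramolecular oxa-Michael addition (6-endo-trig) of the only free phenol closes ring B and sets C2 (R) under catalyst control, as known for closely related o-tigloylphenols, and the amine then equilibrates C3 through the enol to the trans, diequatorial isomer.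

**Step 12**
Reactants: 26 (2R,3R)-trans-2,3-dimethylchromanone bis(silyl ether)
Product: 27 5,7-dihydroxychromanone (acylphloroglucinol)
Conditions: Bu4NF (2.5 equiv), AcOH (2.5 equiv), THF, 0 °C, argon
Reagents that add atoms: none
Why: Fluoride cleavage of both aryl silyl ethers; the acetic acid buffer suppresses base-induced retro-oxa-Michael opening and lactonisation onto the ester, and the air-sensitive product is used at once.

**Step 13**
Reactants: 27 5,7-dihydroxychromanone; 28 tert-butyl (2-methylbut-3-en-2-yl) carbonate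
Product: 29 methyl ester of the target [(6R)-6-prenyl dearomatised triketone]
Conditions: Pd2(dba)3·CHCl3 (2.5 mol %), DACH-phenyl Trost ligand (7.5 mol %; whichever enantiomer leads to the 6R product), 28 (1.2 equiv), degassed toluene, 0 °C → rt
Reagents that add atoms: none
Why: Tsuji–Trost allylic alkylation with dearomatisation: decarboxylative ionisation gives a π-prenyl complex of divalent palladium and tert-butoxide, the acylphloroglucinol anion attacks the unsubstituted allyl terminus through C6 (flanked by two oxygens and less hindered than C8, O-allylation being reversible under the catalyst), and the chiral ligand pocket discriminates the two faces of ring A so that the C6 quaternary centre is set by catalyst control, the ligand antipode being fixed in a trial run with both.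

**Step 14**
Reactants: 29 methyl ester of the target
Product: 30 target acid CNP0103716.3
Conditions: LiOH·H2O (3 equiv), THF/H2O 3:1, 0 °C → rt; then 1 M HCl to pH 3
Reagents that add atoms: lithium hydroxide, [Li+].[OH-]
Why: Saponification of the methyl ester; under base ring A is a delocalised triketone enolate and so protected from nucleophiles, no stereocentre is α to the ester, and C3 stays in its thermodynamic trans configuration.

**Compound list**
1 | (−)-α-pinene, (1S,5S)-2,6,6-trimethylbicyclo[3.1.1]hept-2-ene | CC1=CC[C@H]2C[C@@H]1C2(C)C | starting material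
2 | (1R,3R)-cis-pinonic acid, 2-[(1R,3R)-3-acetyl-2,2-dimethylcyclobutyl]acetic acid | CC(=O)[C@@H]1C[C@H](CC(=O)O)C1(C)C | intermediate
3 | methyl 2-[(1R,3R)-3-acetyl-2,2-dimethylcyclobutyl]acetate | CC(=O)[C@@H]1C[C@H](CC(=O)OC)C1(C)C | intermediate
4 | methyl 2-[(1R,3S)-2,2-dimethyl-3-(prop-1-en-2-yl)cyclobutyl]acetate | C=C(C)[C@@H]1C[C@H](CC(=O)OC)C1(C)C | intermediate
5 | lithium 1,1-dibromo-3-[(1R,3S)-2,2-dimethyl-3-(prop-1-en-2-yl)cyclobutyl]prop-1-en-2-olate | [Li+].[O-]C(=C(Br)Br)C[C@H]1C[C@@H](C(C)=C)C1(C)C | intermediate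
6 | lithium 3-[(1R,3S)-2,2-dimethyl-3-(prop-1-en-2-yl)cyclobutyl]prop-1-yn-1-olate | [Li+].[O-]C#CC[C@H]1C[C@@H](C(C)=C)C1(C)C | intermediate
7 | {3-[(1R,3S)-2,2-dimethyl-3-(prop-1-en-2-yl)cyclobutyl]prop-1-yn-1-yl}oxy(triisopropyl)silane | CC(C)[Si](OC#CC[C@H]1C[C@@H](C(C)=C)C1(C)C)(C(C)C)C(C)C | intermediate
8 | 3-phenylglutaric anhydride (4-phenyloxane-2,6-dione) | O=C1CC(CC(=O)O1)c1ccccc1 | starting material
9 | (3S)-5-methoxy-5-oxo-3-phenylpentanoic acid | OC(=O)C[C@@H](CC(=O)OC)c1ccccc1 | intermediate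
10 | methyl (3R)-5-chloro-5-oxo-3-phenylpentanoate | COC(=O)C[C@H](CC(=O)Cl)c1ccccc1 | intermediate
11 | aldoketene, methyl (3R)-5-oxo-3-phenylpent-4-enoate | COC(=O)C[C@H](C=C=O)c1ccccc1 | intermediate
12 | methyl (3R)-3-[3-{[(1R,3S)-2,2-dimethyl-3-(prop-1-en-2-yl)cyclobutyl]methyl}-4-oxo-2-(triisopropylsilyloxy)cyclobut-2-en-1-yl]-3-phenylpropanoate (epimer mixture at cyclobutenone C1) | COC(=O)C[C@H](C1C(=O)C(C[C@H]2C[C@@H](C(C)=C)C2(C)C)=C1O[Si](C(C)C)(C(C)C)C(C)C)c1ccccc1 | intermediate
13 | 3,3-diethoxyprop-1-yne | C#CC(OCC)OCC | starting material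
14 | lithium 3,3-diethoxyprop-1-yn-1-ide | [Li]C#CC(OCC)OCC | intermediate
15 | lithium 3,3-diethoxyprop-1-yn-1-olate | [Li+].[O-]C#CC(OCC)OCC | intermediate
16 | (3,3-diethoxyprop-1-yn-1-yl)oxy(triisopropyl)silane | CCOC(OCC)C#CO[Si](C(C)C)(C(C)C)C(C)C | intermediate
17 | vinylketene from ring opening of 12 (ketene carbon bears the cyclobutylmethyl group; Z-configured siloxyvinyl unit ending in the (R)-CH(Ph)CH2CO2Me chain) | O=C=C(C[C@H]1C[C@@H](C(C)=C)C1(C)C)/C(O[Si](C(C)C)(C(C)C)C(C)C)=C/[C@@H](CC(=O)OC)c1ccccc1 | intermediate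
18 | vinylcyclobutenone, 2-(diethoxymethyl)-3-siloxy-4-(cyclobutylmethyl)-4-(siloxyvinyl)cyclobut-2-enone (mixture at the quaternary ring carbon) | O=C1C(C(OCC)OCC)=C(O[Si](C(C)C)(C(C)C)C(C)C)C1(C[C@H]2C[C@@H](C(C)=C)C2(C)C)/C(O[Si](C(C)C)(C(C)C)C(C)C)=C/[C@@H](CC(=O)OC)c1ccccc1 | intermediate
19 | dienylketene from ring opening of 18 | O=C=C(C(OCC)OCC)/C(O[Si](C(C)C)(C(C)C)C(C)C)=C(C[C@H]1C[C@@H](C(C)=C)C1(C)C)\C(O[Si](C(C)C)(C(C)C)C(C)C)=C\[C@@H](CC(=O)OC)c1ccccc1 | intermediate
20 | cyclohexa-2,4-dienone from 6π closure of 19 (mixture at the ring CH) | O=C1C(C(OCC)OCC)=C(O[Si](C(C)C)(C(C)C)C(C)C)C(C[C@H]2C[C@@H](C(C)=C)C2(C)C)=C(O[Si](C(C)C)(C(C)C)C(C)C)C1[C@@H](CC(=O)OC)c1ccccc1 | intermediate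
21 | methyl (3S)-3-[3-(diethoxymethyl)-5-{[(1R,3S)-2,2-dimethyl-3-(prop-1-en-2-yl)cyclobutyl]methyl}-2-hydroxy-4,6-bis(triisopropylsilyloxy)phenyl]-3-phenylpropanoate | Oc1c(C(OCC)OCC)c(O[Si](C(C)C)(C(C)C)C(C)C)c(C[C@H]2C[C@@H](C(C)=C)C2(C)C)c(O[Si](C(C)C)(C(C)C)C(C)C)c1[C@@H](CC(=O)OC)c1ccccc1 | intermediate
22 | methyl (3S)-3-[5-{[(1R,3S)-2,2-dimethyl-3-(prop-1-en-2-yl)cyclobutyl]methyl}-3-formyl-2-hydroxy-4,6-bis(triisopropylsilyloxy)phenyl]-3-phenylpropanoate | Oc1c(C=O)c(O[Si](C(C)C)(C(C)C)C(C)C)c(C[C@H]2C[C@@H](C(C)=C)C2(C)C)c(O[Si](C(C)C)(C(C)C)C(C)C)c1[C@@H](CC(=O)OC)c1ccccc1 | intermediate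
23 | but-2-yne | CC#CC | starting material
24 | methyl (3S)-3-[5-{[(1R,3S)-2,2-dimethyl-3-(prop-1-en-2-yl)cyclobutyl]methyl}-2-hydroxy-3-[(2E)-2-methylbut-2-enoyl]-4,6-bis(triisopropylsilyloxy)phenyl]-3-phenylpropanoate | Oc1c(C(=O)/C(C)=C/C)c(O[Si](C(C)C)(C(C)C)C(C)C)c(C[C@H]2C[C@@H](C(C)=C)C2(C)C)c(O[Si](C(C)C)(C(C)C)C(C)C)c1[C@@H](CC(=O)OC)c1ccccc1 | intermediate
25 | methyl (3S)-3-[(2R,3S)-6-{[(1R,3S)-2,2-dimethyl-3-(prop-1-en-2-yl)cyclobutyl]methyl}-2,3-dimethyl-4-oxo-5,7-bis(triisopropylsilyloxy)chroman-8-yl]-3-phenylpropanoate (cis) | COC(=O)C[C@H](c1c2O[C@H](C)[C@H](C)C(=O)c2c(O[Si](C(C)C)(C(C)C)C(C)C)c(C[C@H]2C[C@@H](C(C)=C)C2(C)C)c1O[Si](C(C)C)(C(C)C)C(C)C)c1ccccc1 | intermediate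
26 | methyl (3S)-3-[(2R,3R)-6-{[(1R,3S)-2,2-dimethyl-3-(prop-1-en-2-yl)cyclobutyl]methyl}-2,3-dimethyl-4-oxo-5,7-bis(triisopropylsilyloxy)chroman-8-yl]-3-phenylpropanoate (trans) | COC(=O)C[C@H](c1c2O[C@H](C)[C@@H](C)C(=O)c2c(O[Si](C(C)C)(C(C)C)C(C)C)c(C[C@H]2C[C@@H](C(C)=C)C2(C)C)c1O[Si](C(C)C)(C(C)C)C(C)C)c1ccccc1 | intermediate
27 | methyl (3S)-3-[(2R,3R)-6-{[(1R,3S)-2,2-dimethyl-3-(prop-1-en-2-yl)cyclobutyl]methyl}-5,7-dihydroxy-2,3-dimethyl-4-oxochroman-8-yl]-3-phenylpropanoate | COC(=O)C[C@H](c1c2O[C@H](C)[C@@H](C)C(=O)c2c(O)c(C[C@H]2C[C@@H](C(C)=C)C2(C)C)c1O)c1ccccc1 | intermediate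
28 | tert-butyl (2-methylbut-3-en-2-yl) carbonate | C=CC(C)(C)OC(=O)OC(C)(C)C | starting material
29 | methyl (3S)-3-[(2R,3R,6R)-6-{[(1R,3S)-2,2-dimethyl-3-(prop-1-en-2-yl)cyclobutyl]methyl}-5-hydroxy-2,3-dimethyl-6-(3-methylbut-2-en-1-yl)-4,7-dioxo-3,4,6,7-tetrahydro-2H-chromen-8-yl]-3-phenylpropanoate | C=C(C)[C@@H]1C[C@H](C[C@@]2(CC=C(C)C)C(=O)C([C@@H](CC(=O)OC)c3ccccc3)=C3O[C@H](C)[C@@H](C)C(=O)C3=C2O)C1(C)C | intermediate
30 | (3S)-3-[(2R,3R,6R)-6-{[(1R,3S)-2,2-dimethyl-3-(prop-1-en-2-yl)cyclobutyl]methyl}-5-hydroxy-2,3-dimethyl-6-(3-methylbut-2-en-1-yl)-4,7-dioxo-3,4,6,7-tetrahydro-2H-chromen-8-yl]-3-phenylpropanoic acid (CNP0103716.3) | C=C(C)[C@@H]1C[C@H](C[C@@]2(CC=C(C)C)C(=O)C([C@@H](CC(=O)O)c3ccccc3)=C3O[C@H](C)[C@@H](C)C(=O)C3=C2O)C1(C)C | target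

**Totals**
Total step count: 14. Longest linear sequence: 11 steps (steps 1–4, 7, 9–14).

**Steps most likely to fail, with fallbacks**

Step 9. The process at risk is the [2+2] union itself. The α-branched vinylketene 17 and the bulky, acetal-bearing siloxyalkyne 16 may combine too slowly, so that the ketene is lost to dimerisation or to O-acylation of phenol already formed. The fallback sets out from cyclobutenone 12. The same thermal annulation is run with the small, commercially available ethoxyacetylene (toluene, 80 °C), which should give the C4a-unsubstituted 5-ethoxy phenol F1. Magnesium-mediated ortho-formylation of its single free ring position (MgCl2, Et3N, paraformaldehyde, MeCN, reflux) gives salicylaldehyde F2. Hydroacylation of but-2-yne as in step 10 gives tigloyl ketone F3, and quinine-catalysed oxa-Michael closure as in step 11 gives 5-ethoxychromanone F4. Chelation-assisted cleavage of the ethyl ether peri to the C4 carbonyl (MgI2·OEt2, toluene, 60 °C) gives 5-hydroxychromanone F5, and Bu4NF/AcOH desilylation returns to the route at diol 27.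

Step 13. The process at risk is poor discrimination of the two faces of ring A by the catalyst, since the resident stereocentres are remote and give no help; O-prenylation or attack at the tertiary allyl terminus may also compete. The fallback sets out from diol 27. Mitsunobu etherification of the non-chelated C7 hydroxyl with (S)-but-3-en-2-ol (PPh3, DIAD, THF; inversion) gives the (R)-but-3-en-2-yl aryl ether F6. Heating (toluene, 90–110 °C) should trigger a dearomatising aromatic Claisen rearrangement to C6 through a chair transition state with the methyl group equatorial. This transfers the configuration of the ether carbon to the quaternary centre and gives the (E)-crotyl dienone F7; C8, the other ortho carbon, is more hindered and C4a, para, is blocked. Cross-metathesis with 2-methylbut-2-ene (second-generation Hoveyda–Grubbs catalyst) exchanges the crotyl terminus for the prenyl terminus and returns to the route at ester 29.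

Step 11. The process at risk is insufficient enantiofacial control in the conjugate addition (a possible mismatch with the benzylic centre next to the phenol) and erosion of C2 by reversible ring opening during the C3 equilibration. The fallback sets out from aldehyde 22 and replaces steps 10 and 11. Mitsunobu etherification of the phenol with (S)-but-3-en-2-ol (inversion) gives the (R)-allylic ether F8. N-heterocyclic-carbene-catalysed intramolecular hydroacylation of the unactivated alkene (triazolium precatalyst, DBU, dioxane, 80 °C) then closes ring B with C2 taken from the chiral pool and C3 settling trans, returning to the route at chromanone 26.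

**Further compounds**
F1 | step 9 | methyl (3S)-3-[5-{[(1R,3S)-2,2-dimethyl-3-(prop-1-en-2-yl)cyclobutyl]methyl}-4-ethoxy-2-hydroxy-6-(triisopropylsilyloxy)phenyl]-3-phenylpropanoate | Oc1cc(OCC)c(C[C@H]2C[C@@H](C(C)=C)C2(C)C)c(O[Si](C(C)C)(C(C)C)C(C)C)c1[C@@H](CC(=O)OC)c1ccccc1
F2 | step 9 | methyl (3S)-3-[5-{[(1R,3S)-2,2-dimethyl-3-(prop-1-en-2-yl)cyclobutyl]methyl}-4-ethoxy-3-formyl-2-hydroxy-6-(triisopropylsilyloxy)phenyl]-3-phenylpropanoate | Oc1c(C=O)c(OCC)c(C[C@H]2C[C@@H](C(C)=C)C2(C)C)c(O[Si](C(C)C)(C(C)C)C(C)C)c1[C@@H](CC(=O)OC)c1ccccc1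
F3 | step 9 | methyl (3S)-3-[5-{[(1R,3S)-2,2-dimethyl-3-(prop-1-en-2-yl)cyclobutyl]methyl}-4-ethoxy-2-hydroxy-3-[(2E)-2-methylbut-2-enoyl]-6-(triisopropylsilyloxy)phenyl]-3-phenylpropanoate | Oc1c(C(=O)/C(C)=C/C)c(OCC)c(C[C@H]2C[C@@H](C(C)=C)C2(C)C)c(O[Si](C(C)C)(C(C)C)C(C)C)c1[C@@H](CC(=O)OC)c1ccccc1
F4 | step 9 | methyl (3S)-3-[(2R,3R)-6-{[(1R,3S)-2,2-dimethyl-3-(prop-1-en-2-yl)cyclobutyl]methyl}-5-ethoxy-2,3-dimethyl-4-oxo-7-(triisopropylsilyloxy)chroman-8-yl]-3-phenylpropanoate | COC(=O)C[C@H](c1c2O[C@H](C)[C@@H](C)C(=O)c2c(OCC)c(C[C@H]2C[C@@H](C(C)=C)C2(C)C)c1O[Si](C(C)C)(C(C)C)C(C)C)c1ccccc1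
F5 | step 9 | methyl (3S)-3-[(2R,3R)-6-{[(1R,3S)-2,2-dimethyl-3-(prop-1-en-2-yl)cyclobutyl]methyl}-5-hydroxy-2,3-dimethyl-4-oxo-7-(triisopropylsilyloxy)chroman-8-yl]-3-phenylpropanoate | COC(=O)C[C@H](c1c2O[C@H](C)[C@@H](C)C(=O)c2c(O)c(C[C@H]2C[C@@H](C(C)=C)C2(C)C)c1O[Si](C(C)C)(C(C)C)C(C)C)c1ccccc1
F6 | step 13 | methyl (3S)-3-[(2R,3R)-7-{[(2R)-but-3-en-2-yl]oxy}-6-{[(1R,3S)-2,2-dimethyl-3-(prop-1-en-2-yl)cyclobutyl]methyl}-5-hydroxy-2,3-dimethyl-4-oxochroman-8-yl]-3-phenylpropanoate | COC(=O)C[C@H](c1c2O[C@H](C)[C@@H](C)C(=O)c2c(O)c(C[C@H]2C[C@@H](C(C)=C)C2(C)C)c1O[C@H](C)C=C)c1ccccc1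
F7 | step 13 | methyl (3S)-3-[(2R,3R,6R)-6-[(2E)-but-2-en-1-yl]-6-{[(1R,3S)-2,2-dimethyl-3-(prop-1-en-2-yl)cyclobutyl]methyl}-5-hydroxy-2,3-dimethyl-4,7-dioxo-3,4,6,7-tetrahydro-2H-chromen-8-yl]-3-phenylpropanoate | C=C(C)[C@@H]1C[C@H](C[C@@]2(C/C=C/C)C(=O)C([C@@H](CC(=O)OC)c3ccccc3)=C3O[C@H](C)[C@@H](C)C(=O)C3=C2O)C1(C)C
F8 | step 11 | methyl (3S)-3-[2-{[(2R)-but-3-en-2-yl]oxy}-5-{[(1R,3S)-2,2-dimethyl-3-(prop-1-en-2-yl)cyclobutyl]methyl}-3-formyl-4,6-bis(triisopropylsilyloxy)phenyl]-3-phenylpropanoate | C=C[C@@H](C)Oc1c(C=O)c(O[Si](C(C)C)(C(C)C)C(C)C)c(C[C@H]2C[C@@H](C(C)=C)C2(C)C)c(O[Si](C(C)C)(C(C)C)C(C)C)c1[C@@H](CC(=O)OC)c1ccccc1
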